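**Retrosynthetic overview**

1. Ring labels: A is the benzene with C5–OH and C6–CH3, F the dimethylpyran fused to it at C7–C8, C the 4-pyranone, D the furan, B the second benzene, E the dihydropyran with the trans-diol. The strategy rests on C2 of ring C, which is bonded to both O1 and the ring D oxygen and is therefore the carbonyl carbon of a benzofuran-2(3H)-one (rings B, D, E), and on C8a of ring A, which lies ortho to the C4 ketone and can carry fluorine.
2. Ring C is cut at C3–C4 (C-acylation of the lactone enolate) and at O1–C8a (SNAr on the aryl fluoride), giving lactone 23 and ortho-fluoro acid chloride 8.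
3. Acid chloride 8 comes from 1-fluoro-3,5-dimethoxybenzene: methyl between the oxygens, ring F by enal annulation, carboxyl by lithiation between F and OMOM.
4. Lactone 23 comes from 2,5-dimethoxyphenol: ring E by enal annulation, ring B taken to the quinone, trans-diol by Jacobsen–Katsuki epoxidation and anti hydrolysis on the dipivalate, ring D by malonate addition to the quinone and lactonisation.
5. Ring order: F and E (in separate branches), then D, then C in the key step; the four MOM ethers are removed last.

Key step: step 16

Remark: n-BuLi without amine additive is assumed to deprotonate 1 at C4 between the two methoxy groups (coordination control), not next to fluorine; lactone ester 21 is drawn as its enol tautomer.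

**Ring A branch**

Step 1
Reactants: 1 1-fluoro-3,5-dimethoxybenzene
Product: 2 5-fluoro-1,3-dimethoxy-2-methylbenzene
Conditions: n-BuLi, THF, −78 → 0 °C; MeI, −78 → 25 °C
Reagents that add atoms: iodomethane, CI
Why: Directed ortho-metalation, in which n-BuLi is held by both methoxy groups and removes the C4 proton between them, followed by SN2 methylation of the aryllithium.

Step 2
Reactants: 2 5-fluoro-1,3-dimethoxy-2-methylbenzene
Product: 3 5-fluoro-2-methylbenzene-1,3-diol
Conditions: BBr3, CH2Cl2, −78 → 25 °C; H2O
Reagents that add atoms: none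
Why: Lewis acid ether cleavage, in which BBr3 complexes each aryl methyl ether and bromide removes the methyl group by SN2, leaving the aryl C–F bond untouched.

Step 3
Reactants: 3 5-fluoro-2-methylbenzene-1,3-diol; 4 3-methylbut-2-enal
Product: 5 5-fluoro-2,2,8-trimethyl-2H-chromen-7-ol
Conditions: ethylenediammonium diacetate (10 mol %), toluene, 110 °C
Reagents that add atoms: none
Why: Formal [3+3] chromene annulation (Knoevenagel-type attack of the ring carbon ortho to one hydroxyl and para to the other, dehydration to the ortho-quinone methide, oxa-6π electrocyclisation); the methyl group blocks the carbon between the oxygens and the two open sites are equivalent, so one equivalent of enal should give a single mono-chromene.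

Step 4
Reactants: 5 5-fluoro-2,2,8-trimethyl-2H-chromen-7-ol
Product: 6 5-fluoro-7-(methoxymethoxy)-2,2,8-trimethyl-2H-chromene
Conditions: MOMCl, iPr2NEt, CH2Cl2, 0 → 25 °C
Reagents that add atoms: chloromethyl methyl ether, COCCl
Why: Williamson-type O-alkylation of the phenol, giving a group that protects the later C5 hydroxyl and directs the next lithiation.

Step 5
Reactants: 6 5-fluoro-7-(methoxymethoxy)-2,2,8-trimethyl-2H-chromene
Product: 7 5-fluoro-7-(methoxymethoxy)-2,2,8-trimethyl-2H-chromene-6-carboxylic acid
Conditions: n-BuLi, THF, −78 °C; CO2; aq. HCl to pH 3, 0 °C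
Reagents that add atoms: carbon dioxide, O=C=O
Why: Directed ortho-metalation at the only ring C–H, acidified by the flanking fluorine and chelated by the MOM ether, then carboxylation; −78 °C keeps the ortho-fluoro aryllithium from losing LiF to an aryne.

Step 6
Reactants: 7 5-fluoro-7-(methoxymethoxy)-2,2,8-trimethyl-2H-chromene-6-carboxylic acid
Product: 8 5-fluoro-7-(methoxymethoxy)-2,2,8-trimethyl-2H-chromene-6-carbonyl chloride
Conditions: 1-chloro-N,N,2-trimethylprop-1-en-1-amine, CH2Cl2, 0 → 25 °C; evaporated and used crude at once
Reagents that add atoms: 1-chloro-N,N,2-trimethylprop-1-en-1-amine, CC(C)=C(Cl)N(C)C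
Why: The α-chloroenamine converts the acid into the acid chloride through an acyloxyiminium chloride under neutral conditions without HCl, so the ortho MOM ether and the chromene should survive.

**Rings B, D, E branch**

Step 7
Reactants: 9 2,5-dimethoxyphenol; 4 3-methylbut-2-enal
Product: 10 5,8-dimethoxy-2,2-dimethyl-2H-chromene
Conditions: PhB(OH)2, AcOH, toluene, reflux (Dean–Stark)
Reagents that add atoms: none
Why: Phenylboronic acid-mediated ortho-specific condensation of a phenol with an enal (2-phenyl-4H-1,3,2-benzodioxaborin, thermal release of the ortho-quinone methide, oxa-6π electrocyclisation); C6 is the only free ortho position, so ring E forms between the phenol oxygen and C6.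

Step 8
Reactants: 10 5,8-dimethoxy-2,2-dimethyl-2H-chromene
Product: 11 2,2-dimethyl-2H-chromene-5,8-dione
Conditions: (NH4)2Ce(NO3)6, MeCN/H2O, 0 °C
Reagents that add atoms: water, O
Why: Oxidative demethylation of a para-dimethoxyarene by tetravalent cerium through the arene radical cation and ipso attack of water, giving the 5,8-quinone and leaving the tertiary ring ether in place.

Step 9
Reactants: 11 2,2-dimethyl-2H-chromene-5,8-dione
Product: 13 2,2-dimethyl-2H-chromene-5,8-diyl bis(2,2-dimethylpropanoate), via hydroquinone 12 (not isolated)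
Conditions: Na2S2O4, EtOAc/H2O, 25 °C; then PivCl, Et3N, DMAP (cat.), CH2Cl2, 0 → 25 °C
Reagents that add atoms: pivaloyl chloride, CC(C)(C)C(=O)Cl
Why: Dithionite reduction of the quinone and acylation of both phenols; the pivalates tolerate the hypochlorite of the next step and turn the ring B oxygens into weak donors, so that the benzylic oxirane made there should not be ionised by the arene.

Step 10
Reactants: 13 2,2-dimethyl-2H-chromene-5,8-diyl bis(2,2-dimethylpropanoate)
Product: 15 (3R,4S)-3,4-dihydroxy-2,2-dimethylchromane-5,8-diyl bis(2,2-dimethylpropanoate), via epoxide 14 (not isolated)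
Conditions: (R,R)-N,N'-bis(3,5-di-tert-butylsalicylidene)cyclohexane-1,2-diamine manganese chloride C36H52ClMnN2O2 (trivalent manganese, 4 mol %), NaOCl (aq., pH 11.3), 4-phenylpyridine N-oxide, CH2Cl2, 0 °C; then 0.5 M aq. H2SO4, acetone, 25 °C
Reagents that add atoms: sodium hypochlorite, [Na+].[O-]Cl; water, O
Why: Jacobsen–Katsuki epoxidation of a cis-disubstituted 2,2-dimethylchromene, in which the (R,R)-ligand fixes the alkene face and thereby C3 (R) in the (3R,4R)-oxide, then acid-catalysed anti opening by water at the benzylic C4 with inversion, which sets C4 (S) relative to C3 and gives the trans-diol.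

Step 11
Reactants: 15 (3R,4S)-3,4-dihydroxy-2,2-dimethylchromane-5,8-diyl bis(2,2-dimethylpropanoate)
Product: 16 (3R,4S)-3,4-bis(methoxymethoxy)-2,2-dimethylchromane-5,8-diyl bis(2,2-dimethylpropanoate)
Conditions: MOMCl, iPr2NEt, n-Bu4NI (cat.), 1,2-dichloroethane, 60 °C
Reagents that add atoms: chloromethyl methyl ether, COCCl
Why: Both secondary hydroxyls are alkylated by the chloromethyl ether with iodide catalysis; the aryl pivalates are stable to the amine base and no stereocentre is touched.

Step 12
Reactants: 16 (3R,4S)-3,4-bis(methoxymethoxy)-2,2-dimethylchromane-5,8-diyl bis(2,2-dimethylpropanoate)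
Product: 18 (3R,4S)-3,4-bis(methoxymethoxy)-2,2-dimethyl-3,4-dihydro-2H-chromene-5,8-dione, via hydroquinone 17 (not isolated)
Conditions: NaOMe, MeOH/THF, 0 → 25 °C, argon; AcOH; then PhI(OAc)2, MeCN/H2O, 0 °C
Reagents that add atoms: none
Why: Methoxide transesterification frees the hydroquinone, which PhI(OAc)2 oxidises by two electrons to the quinone under conditions that leave the MOM acetals alone.

Step 13
Reactants: 18 (3R,4S)-3,4-bis(methoxymethoxy)-2,2-dimethyl-3,4-dihydro-2H-chromene-5,8-dione; 19 dimethyl malonate
Product: 21 methyl ester of the C5–C6 fused 3-carboxy lactone of (3R,4S)-8-hydroxy-3,4-bis(methoxymethoxy)-2,2-dimethylchromane (enol form), via malonate adduct 20 (not isolated)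
Conditions: NaH, 19 (1.5 equiv), THF, 0 °C; 18 added slowly, −20 → 25 °C, argon; AcOH
Reagents that add atoms: none
Why: Michael addition of NaCH(CO2Me)2 to the quinone, where O1 makes C5=O a vinylogous ester so the enone of C8=O accepts the nucleophile at its β-carbon C6; after tautomerisation to the hydroquinone the C5 hydroxyl closes the five-membered lactone onto one ester, driven by the stabilised β-dicarbonyl enolate, which is the known route from quinones and malonates to 3-alkoxycarbonyl benzofuran-2(3H)-ones.

Step 14
Reactants: 21 lactone ester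
Product: 22 (3R,4S)-8-hydroxy-3,4-bis(methoxymethoxy)-2,2-dimethylchromane with a furan-2(3H)-one fused at C5–C6 (lactone O on C5, CH2 on C6)
Conditions: LiCl (0.2 equiv), DMSO/H2O (10:1), 120 °C, argon
Reagents that add atoms: none
Why: Krapcho-type dealkoxycarbonylation of a β-dicarbonyl ester in wet DMSO: demethylation by chloride or hydrolytic opening of the activated aryl lactone gives an arylmalonic half-acid that loses CO2, and the hydroxy ester re-closes to the five-membered lactone.

Step 15
Reactants: 22 hydroxy lactone
Product: 23 tri-MOM benzofuran-2(3H)-one of rings B, D, E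
Conditions: MOMCl, iPr2NEt, CH2Cl2, 0 °C, argon
Reagents that add atoms: chloromethyl methyl ether, COCCl
Why: The neutral phenol is alkylated by the chloromethyl ether, whereas iPr2NEt is too weak a base to enolise the lactone methylene appreciably, so O-alkylation of the phenol should prevail over alkylation at C3.

**Union and end game**

Step 16
Reactants: 23 tri-MOM benzofuran-2(3H)-one; 8 5-fluoro-7-(methoxymethoxy)-2,2,8-trimethyl-2H-chromene-6-carbonyl chloride
Product: 25 tetra-MOM ether of the target, via 3-aroyl lactone 24 (not isolated)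
Conditions: LiN(SiMe3)2 (1.05 equiv), THF, −78 °C; 8 (1.1 equiv), −78 → 0 °C; DMAP (0.2 equiv), 25 °C; Cs2CO3 (2.5 equiv), DMF, 70 °C
Reagents that add atoms: none
Why: The enolate of 23 is acylated by 8 at carbon or oxygen, DMAP carries any enol ester acyl group over to C3 through an N-acylpyridinium/enolate ion pair (Black-type O-to-C rearrangement), and Cs2CO3 holds the strongly acidic 3-aroyl lactone 24 as its enolate, which forms the C3–C4 bond irreversibly. The enolate oxygen on C2 then adds to the fluorine-bearing carbon ortho to the aryl ketone and fluoride leaves from the Meisenheimer intermediate, an intramolecular SNAr that closes the six-membered ring C through the O1–C8a bond. The closest known reaction type is the tandem C-acylation and SNAr of active methylene compounds such as malonates and β-keto esters with 2-fluorobenzoyl chlorides to give chromones. No stereocentre is formed, and the two in ring E are remote and held as base-stable MOM ethers. The step needs C- over O-acylation, secured by the acyl shuttle and the much higher acidity of the C-acyl product, and a single site of ring closure, secured because only C8a carries a leaving group, the ketone oxygen cannot reach it and the ring D oxygen is already tied into the lactone, so neither a coumestan nor a C5-linked isomer can form.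

Step 17
Reactants: 25 tetra-MOM ether of the target
Product: 26 CNP0351839.1
Conditions: Me2BBr, CH2Cl2, −78 °C; then THF/aq. NaHCO3, 0 °C
Reagents that add atoms: none
Why: Me2BBr complexes the acetal oxygens and cleaves each O–CH2–O unit at −78 °C to species that the bicarbonate work-up hydrolyses; no bond to the carbinol carbons of ring E is broken and no protic acid or alcohol is present, so the benzylic trans-diol and ring F should survive.

**Compound list**

1 | 1-fluoro-3,5-dimethoxybenzene | COc1cc(F)cc(OC)c1 | starting material
2 | 5-fluoro-1,3-dimethoxy-2-methylbenzene | COc1cc(F)cc(OC)c1C | intermediate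
3 | 5-fluoro-2-methylbenzene-1,3-diol | Cc1c(O)cc(F)cc1O | intermediate
4 | 3-methylbut-2-enal | CC(C)=CC=O | starting material
5 | 5-fluoro-2,2,8-trimethyl-2H-chromen-7-ol | Cc1c(O)cc(F)c2C=CC(C)(C)Oc12 | intermediate
6 | 5-fluoro-7-(methoxymethoxy)-2,2,8-trimethyl-2H-chromene | COCOc1cc(F)c2C=CC(C)(C)Oc2c1C | intermediate
7 | 5-fluoro-7-(methoxymethoxy)-2,2,8-trimethyl-2H-chromene-6-carboxylic acid | COCOc1c(C(=O)O)c(F)c2C=CC(C)(C)Oc2c1C | intermediate
8 | 5-fluoro-7-(methoxymethoxy)-2,2,8-trimethyl-2H-chromene-6-carbonyl chloride | COCOc1c(C(=O)Cl)c(F)c2C=CC(C)(C)Oc2c1C | intermediate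
9 | 2,5-dimethoxyphenol | COc1ccc(OC)c(O)c1 | starting material
10 | 5,8-dimethoxy-2,2-dimethyl-2H-chromene | COc1ccc(OC)c2c1OC(C)(C)C=C2 | intermediate
11 | 2,2-dimethyl-2H-chromene-5,8-dione | CC1(C)C=CC2=C(O1)C(=O)C=CC2=O | intermediate
12 | 2,2-dimethyl-2H-chromene-5,8-diol (not isolated) | CC1(C)C=Cc2c(O)ccc(O)c2O1 | intermediate
13 | 2,2-dimethyl-2H-chromene-5,8-diyl bis(2,2-dimethylpropanoate) | CC(C)(C)C(=O)Oc1ccc(OC(=O)C(C)(C)C)c2c1OC(C)(C)C=C2 | intermediate
14 | (3R,4R)-3,4-epoxy-2,2-dimethylchromane-5,8-diyl bis(2,2-dimethylpropanoate) (not isolated) | CC(C)(C)C(=O)Oc1ccc(OC(=O)C(C)(C)C)c2c1OC(C)(C)[C@@H]3O[C@H]23 | intermediate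
15 | (3R,4S)-3,4-dihydroxy-2,2-dimethylchromane-5,8-diyl bis(2,2-dimethylpropanoate) | CC(C)(C)C(=O)Oc1ccc(OC(=O)C(C)(C)C)c2c1OC(C)(C)[C@H](O)[C@H]2O | intermediate
16 | (3R,4S)-3,4-bis(methoxymethoxy)-2,2-dimethylchromane-5,8-diyl bis(2,2-dimethylpropanoate) | CC(C)(C)C(=O)Oc1ccc(OC(=O)C(C)(C)C)c2c1OC(C)(C)[C@H](OCOC)[C@H]2OCOC | intermediate
17 | (3R,4S)-3,4-bis(methoxymethoxy)-2,2-dimethylchromane-5,8-diol (not isolated) | Oc1ccc(O)c2c1OC(C)(C)[C@H](OCOC)[C@H]2OCOC | intermediate
18 | (3R,4S)-3,4-bis(methoxymethoxy)-2,2-dimethyl-3,4-dihydro-2H-chromene-5,8-dione | O=C1C=CC(=O)C2=C1OC(C)(C)[C@H](OCOC)[C@H]2OCOC | intermediate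
19 | dimethyl malonate | COC(=O)CC(=O)OC | starting material
20 | dimethyl 2-[(3R,4S)-5,8-dihydroxy-3,4-bis(methoxymethoxy)-2,2-dimethylchroman-6-yl]malonate (not isolated) | Oc1cc(C(C(=O)OC)C(=O)OC)c(O)c2c1OC(C)(C)[C@H](OCOC)[C@H]2OCOC | intermediate
21 | (3R,4S)-8-hydroxy-3,4-bis(methoxymethoxy)-2,2-dimethylchromane with a 3-(methoxycarbonyl)furan-2(3H)-one fused at C5–C6 (lactone O on C5), drawn as the 2-hydroxyfuran enol | COC(=O)c1c(O)oc2c3c(c(O)cc12)OC(C)(C)[C@H](OCOC)[C@H]3OCOC | intermediate
22 | (3R,4S)-8-hydroxy-3,4-bis(methoxymethoxy)-2,2-dimethylchromane with a furan-2(3H)-one fused at C5–C6 (lactone O on C5, CH2 on C6) | O=C1Oc2c3c(c(O)cc2C1)OC(C)(C)[C@H](OCOC)[C@H]3OCOC | intermediate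
23 | tri-MOM benzofuran-2(3H)-one of rings B, D, E: the 8-O-methoxymethyl ether of 22 | O=C1Oc2c3c(c(OCOC)cc2C1)OC(C)(C)[C@H](OCOC)[C@H]3OCOC | intermediate
24 | 23 acylated at the lactone CH2 carbon by the aroyl group of 8, drawn as the 2-hydroxybenzofuran enol (not isolated) | Oc1oc2c3c(c(OCOC)cc2c1C(=O)c1c(F)c2C=CC(C)(C)Oc2c(C)c1OCOC)OC(C)(C)[C@H](OCOC)[C@H]3OCOC | intermediate
25 | tetra-MOM ether of the target (MOM on the ring A C5 oxygen, the ring B phenol oxygen and both ring E carbinol oxygens) | Cc1c2c(c3oc4oc5c6c(c(OCOC)cc5c4c(=O)c3c1OCOC)OC(C)(C)[C@H](OCOC)[C@H]6OCOC)C=CC(C)(C)O2 | intermediate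
26 | CNP0351839.1, ring E diol (3R,4S), trans | Cc1c2c(c3oc4oc5c6c(c(O)cc5c4c(=O)c3c1O)OC(C)(C)[C@H](O)[C@H]6O)C=CC(C)(C)O2 | target

**Step count and risks**

Total steps: 17. Longest linear sequence: 11 (steps 7 to 17, from 2,5-dimethoxyphenol).

Most likely to fail:

1. Step 16. The acylation may partition to oxygen or to double acylation without complete acyl transfer, the acid chloride may lose its ortho MOM group by cyclisation onto the acyl carbon, and fluoride displacement may be slow on the donor-substituted ring A. The fallback sets out from acid 7 and lactone 23 and separates the two bond formations with a different acyl donor. Acid 7 is treated with 1-(methylsulfonyl)-1H-benzotriazole and Et3N in THF at 65 °C to give the shelf-stable 1-[5-fluoro-7-(methoxymethoxy)-2,2,8-trimethyl-2H-chromene-6-carbonyl]-1H-benzotriazole F1. The enolate of 23 (LiN(SiMe3)2, 2.1 equiv, THF, −78 → 25 °C) is C-acylated by F1, a known regiospecific C-acylation of enolates, and 24 is now isolated. K2CO3 in DMF at 80 °C then closes ring C in a separate SNAr, and the route is rejoined at 25.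

2. Step 13. Electron transfer between the anion of the hydroquinone adduct and unreacted quinone may scramble oxidation levels, and the malonate may add a second time or attack C7 or C8a. The fallback sets out from quinone 18 and uses a base-free Mukaiyama–Michael addition: 1-(tert-butyldimethylsilyloxy)-1-methoxyethene in MeCN at 0 → 25 °C should add at C6 and aromatise with silyl transfer to the C8 oxygen, giving methyl 2-[(3R,4S)-8-(tert-butyldimethylsilyloxy)-5-hydroxy-3,4-bis(methoxymethoxy)-2,2-dimethylchroman-6-yl]acetate F2, in which the silyl cap prevents redox exchange. Et3N·3HF in THF removes the silyl group, and warming with catalytic pyridinium p-toluenesulfonate in toluene at 80 °C lactonises the C5 hydroxyl onto the ester, rejoining the route at 22 without the decarboxylation step.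

3. Step 1. Deprotonation may occur next to fluorine instead of between the methoxy groups, and that aryllithium would lose LiF to an aryne on warming. The fallback sets out from 1 and blocks the fluorine-flanked positions. LiN(iPr)2 (2.4 equiv) with Me3SiCl present in THF at −78 °C silylates both carbons between F and OMe to give (2-fluoro-4,6-dimethoxy-1,3-phenylene)bis(trimethylsilane) F3. n-BuLi in THF at 0 °C can then only remove the proton between the methoxy groups, and MeI gives (2-fluoro-4,6-dimethoxy-5-methyl-1,3-phenylene)bis(trimethylsilane) F4. CF3CO2H in CH2Cl2 at 25 °C removes both silyl groups by ipso-protodesilylation and returns 2.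

**Further compounds**

F1 | step 16 | 1-[5-fluoro-7-(methoxymethoxy)-2,2,8-trimethyl-2H-chromene-6-carbonyl]-1H-benzotriazole | COCOc1c(C(=O)n2nnc3ccccc32)c(F)c2C=CC(C)(C)Oc2c1C
F2 | step 13 | methyl 2-[(3R,4S)-8-(tert-butyldimethylsilyloxy)-5-hydroxy-3,4-bis(methoxymethoxy)-2,2-dimethylchroman-6-yl]acetate | CC(C)(C)[Si](C)(C)Oc1cc(CC(=O)OC)c(O)c2c1OC(C)(C)[C@H](OCOC)[C@H]2OCOC
F3 | step 1 | (2-fluoro-4,6-dimethoxy-1,3-phenylene)bis(trimethylsilane) | COc1cc(OC)c([Si](C)(C)C)c(F)c1[Si](C)(C)C
F4 | step 1 | (2-fluoro-4,6-dimethoxy-5-methyl-1,3-phenylene)bis(trimethylsilane) | COc1c(C)c(OC)c([Si](C)(C)C)c(F)c1[Si](C)(C)C
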